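**Retrosynthetic overview**

1. Ring numbering: C1 (C=O), C2 (=CH), C3 (=C–OMe), C4 (ketal C), C5 (CH2), C6 (CH–allyl). Three features make the key step possible. C1–C2=C3(OMe) is a C-acylated methyl enol ether. C4 is a fully substituted O,O-ketal carbon in the tether (no H, gem-dialkoxy). C6 is an α-CH that can pass through an sp2 ketene carbon.
2. 13 ⇒ cut C1–C2 and C6–H: allyl(alkyl)ketene 11 carrying the CH2=C(OMe) group. 11 ⇒ allylmalonate dianion 10, whose second carboxylate is a temporary activating group that leaves as CO2.
3. 10 ⇒ malonate 8 ⇒ cut C4–OAr: racemic donor–acceptor vinylcyclopropane 7 + phenol 4 (strain release, enantioconvergent, sets C4).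
4. 7 ⇒ 2,3-dimethoxybutadiene 5 + diazomalonate 6 (C1–C6 assembled in one step). 4 ⇒ 3,4-dimethoxyphenol by O-allylation and Claisen rearrangement.
5. Ring order: arene (bought) → cyclopropane (temporary, opened in step 4) → cyclohexenone (closed last, step 7).

Key step: step 7

Assumption: the absolute sense of induction of the Mg–pybox catalyst in step 4 cannot be read from a model, so the ligand antipode that leads to (R)-8 is fixed in a pilot run and is written here as (S,S).

**Step 1**
Reactants: 1 3,4-dimethoxyphenol; 2 allyl bromide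
Product: 3 4-(allyloxy)-1,2-dimethoxybenzene
Conditions: K2CO3, acetone, reflux
Reagents that add atoms: none
Why: Williamson O-allylation of the phenoxide (SN2 on allyl bromide); no stereocentre is formed.

**Step 2**
Reactants: 3 4-(allyloxy)-1,2-dimethoxybenzene
Product: 4 2-allyl-4,5-dimethoxyphenol
Conditions: N,N-diethylaniline, 200 °C
Reagents that add atoms: none
Why: The aromatic Claisen [3,3] rearrangement goes to the free ortho position that is not flanked by a methoxy group, and the dienone tautomerises to the phenol.

**Step 3**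
Reactants: 5 2,3-dimethoxybuta-1,3-diene; 6 dimethyl 2-diazomalonate
Product: 7 dimethyl 2-methoxy-2-(1-methoxyvinyl)cyclopropane-1,1-dicarboxylate (racemic)
Conditions: Rh2(esp)2 (0.5 mol %), 5 (4 equiv), CH2Cl2, slow addition of 6, 0 → 25 °C
Reagents that add atoms: none
Why: Rh-carbenoid cyclopropanation picks the electron-rich enol-ether C=C, the excess of the symmetric diene holds it at the mono-adduct, and the racemate is acceptable because step 4 is enantioconvergent.

**Step 4**
Reactants: 7 dimethyl 2-methoxy-2-(1-methoxyvinyl)cyclopropane-1,1-dicarboxylate; 4 2-allyl-4,5-dimethoxyphenol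
Product: 8 dimethyl 2-[(2R)-2-(2-allyl-4,5-dimethoxyphenoxy)-2,3-dimethoxybut-3-en-1-yl]propanedioate
Conditions: MgI2 (10 mol %), (S,S)-t-Bu-pybox (12 mol %), 4 (1.2 equiv), 4 Å MS, toluene, 0 °C
Reagents that add atoms: none
Why: Proposed new method: the chelating Mg–pybox Lewis acid binds the geminal diester of racemic 7 and reversibly heterolyses the strained push–pull C–C bond to a 1,2-dimethoxyallyl cation/Mg-malonate ion pair (fast racemisation of 7), phenol 4 then adds through oxygen to the cationic carbon that bears OMe inside the chiral pocket while the malonate is protonated irreversibly, so both enantiomers of 7 funnel into (R)-8, and the product has no acceptor left in conjugation with the ketal and is not re-ionised by the chelated catalyst; the closest known reaction types are the dynamic kinetic asymmetric (3+2) annulation of racemic donor–acceptor cyclopropane-1,1-diesters under Mg–pybox catalysis and the chiral-Lewis-acid ring opening of such cyclopropanes by O–H nucleophiles.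

**Step 5**
Reactants: 8 dimethyl 2-[(2R)-2-(2-allyl-4,5-dimethoxyphenoxy)-2,3-dimethoxybut-3-en-1-yl]propanedioate; 2 allyl bromide
Product: 9 dimethyl 2-allyl-2-[(2R)-2-(2-allyl-4,5-dimethoxyphenoxy)-2,3-dimethoxybut-3-en-1-yl]propanedioate
Conditions: NaH, THF, 0 °C; then 2, 0 → 25 °C
Reagents that add atoms: none
Why: Malonate alkylation (SN2 on allyl bromide); the malonate carbon carries two equal ester groups and is not stereogenic, and the base-stable ketal centre is untouched.

**Step 6**
Reactants: 9 dimethyl 2-allyl-2-[(2R)-2-(2-allyl-4,5-dimethoxyphenoxy)-2,3-dimethoxybut-3-en-1-yl]propanedioate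
Product: 10 dipotassium 2-allyl-2-[(2R)-2-(2-allyl-4,5-dimethoxyphenoxy)-2,3-dimethoxybut-3-en-1-yl]propanedioate
Conditions: KOSiMe3 (2.2 equiv), THF, 40 °C; salt collected and dried, no acidification
Reagents that add atoms: potassium trimethylsilanolate, C[Si](C)(C)[O-].[K+]
Why: Silanolate cleavage of the methyl esters gives the anhydrous dicarboxylate directly, so the acid-labile enol ether and aryl methyl ketal never meet a free malonic acid.

**Step 7**
Reactants: 10 dipotassium 2-allyl-2-[(2R)-2-(2-allyl-4,5-dimethoxyphenoxy)-2,3-dimethoxybut-3-en-1-yl]propanedioate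
Product: 13 (4R,6S)-6-allyl-4-(2-allyl-4,5-dimethoxyphenoxy)-3,4-dimethoxycyclohex-2-en-1-one, via allylketene 11 (not isolated), via ring dienol 12 (not isolated)
Conditions: 2-chloro-1-methylpyridinium iodide (1.1 equiv), 18-crown-6 (10 mol %), 2,6-di-tert-butyl-4-methylphenol (20 mol %), i-Pr2NEt (20 mol %), MeCN–CH2Cl2, 0.01 M, 0 → 25 °C
Reagents that add atoms: none
Why: Proposed new method: O-acylation of the pyridinium salt by one carboxylate of 10 lets the other carboxylate leave as CO2 (Grob-type fragmentation, as in the ketene-forming activation of malonic acids by coupling reagents), which gives ketene 11 under neutral conditions and turns the malonate carbon C6 into an sp2 centre. The terminal CH2 of the methyl enol ether (C2) adds to the ketene carbonyl carbon (C1) in the ketene plane, a 6-endo-trig closure at the enol ether (C2 and C3 both end in the ring, the C1=C6 bond is endocyclic) helped by the gem-dialkoxy carbon C4 in the tether; the closest known reaction types are the intramolecular cycloaddition of ketenes joined by a two-atom tether to a 1,1-disubstituted alkene (same C1-to-CH2 bond) and the C-acylation of enol ethers to β-alkoxy enones. The hindered phenol/amine pair removes the now acidic C2 proton to give dienol 12 and returns a proton to C6, which yields the conjugated vinylogous ester 13 and makes the sequence irreversible. C6 is set in this ketonisation by C4: in 12 the C4–OAr bond stands pseudoaxial (overlap of the C2=C3 π bond with σ*C–OAr, no A(1,2) strain with the C3 methoxy group) and covers one ring face, so the bulky proton donor comes from the other face and the allyl group ends cis to OAr, that is (6S) from (4R). The step needs ring closure to win over ketene dimerisation (high dilution, nucleophilic 1,1-disubstituted enol ether five atoms away), no external trapping of 11 (all by-products and additives are non-nucleophilic) and kinetic rather than thermodynamic protonation (weak hindered base, 25 °C or below, short contact).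

**Compound list**

| No. | Name | SMILES | Role |
|---|---|---|---|
| 1 | 3,4-dimethoxyphenol | COc1ccc(O)cc1OC | starting material |
| 2 | allyl bromide | C=CCBr | starting material |
| 3 | 4-(allyloxy)-1,2-dimethoxybenzene | C=CCOc1ccc(OC)c(OC)c1 | intermediate |
| 4 | 2-allyl-4,5-dimethoxyphenol | C=CCc1cc(OC)c(OC)cc1O | intermediate |
| 5 | 2,3-dimethoxybuta-1,3-diene | C=C(OC)C(=C)OC | starting material |
| 6 | dimethyl 2-diazomalonate | COC(=O)C(=[N+]=[N-])C(=O)OC | starting material |
| 7 | dimethyl 2-methoxy-2-(1-methoxyvinyl)cyclopropane-1,1-dicarboxylate (racemic) | COC(=O)C1(C(=O)OC)CC1(OC)C(=C)OC | intermediate |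
| 8 | dimethyl 2-[(2R)-2-(2-allyl-4,5-dimethoxyphenoxy)-2,3-dimethoxybut-3-en-1-yl]propanedioate | C=CCc1cc(OC)c(OC)cc1O[C@](C(=C)OC)(OC)CC(C(=O)OC)C(=O)OC | intermediate |
| 9 | dimethyl 2-allyl-2-[(2R)-2-(2-allyl-4,5-dimethoxyphenoxy)-2,3-dimethoxybut-3-en-1-yl]propanedioate | C=CCc1cc(OC)c(OC)cc1O[C@](C(=C)OC)(OC)CC(CC=C)(C(=O)OC)C(=O)OC | intermediate |
| 10 | dipotassium 2-allyl-2-[(2R)-2-(2-allyl-4,5-dimethoxyphenoxy)-2,3-dimethoxybut-3-en-1-yl]propanedioate | [K+].[K+].C=CCc1cc(OC)c(OC)cc1O[C@](C(=C)OC)(OC)CC(CC=C)(C([O-])=O)C([O-])=O | intermediate |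
| 11 | (4R)-2-allyl-4-(2-allyl-4,5-dimethoxyphenoxy)-4,5-dimethoxyhexa-1,5-dien-1-one (ketene) | C=CCc1cc(OC)c(OC)cc1O[C@](C(=C)OC)(OC)CC(CC=C)=C=O | intermediate |
| 12 | (4R)-6-allyl-4-(2-allyl-4,5-dimethoxyphenoxy)-3,4-dimethoxycyclohexa-1(6),2-dien-1-ol (enol of 13 toward C6) | C=CCc1cc(OC)c(OC)cc1O[C@]1(OC)CC(CC=C)=C(O)C=C1OC | intermediate |
| 13 | (4R,6S)-6-allyl-4-(2-allyl-4,5-dimethoxyphenoxy)-3,4-dimethoxycyclohex-2-en-1-one | C=CCc1cc(OC)c(OC)cc1O[C@]1(OC)C[C@H](CC=C)C(=O)C=C1OC | target |

Total step count: 7. Longest linear sequence: 6 steps (1 → 3 → 4 → 8 → 9 → 10 → 13).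

**Steps most likely to fail**

**Step 7 (labelled).**
- The ketene may be used up by dimerisation or by acyl transfer to unreacted carboxylate before the enol ether closes the ring.
- At the dienol stage, loss of the aryloxy group followed by aromatisation can compete.
- Protonation at C6 may show poor facial selectivity, or the centre may equilibrate afterwards.

The fallback sets out from 9 and comes back at 13. One ester of 9 is cleaved with one equivalent of KOSiMe3 to potassium half-ester salt F1. Oxalyl chloride turns this into malonyl chloride half-ester F2. F2 has no α-H, so it cannot form a ketene, and it acylates the tethered enol ether directly (2,6-lutidine, CH2Cl2). This is the known C-acylation of enol ethers by activated acid chlorides, and it gives quaternary β-keto ester F3. A second silanolate cleavage gives potassium β-keto carboxylate F4, which loses CO2 on buffering to pH 6–7 (NaH2PO4) and ketonises through 12 to 13.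

**Step 4 (labelled).**
- Facial discrimination at the planar cation may be insufficient.
- The electron-rich phenol may attack through carbon, or at the CH2 terminus of the allyl cation.
- The ion pair may collapse to the cyclopentene (vinylcyclopropane rearrangement).

The fallback sets out from 7 and comes back at 10. Racemic 7 is opened with 4 under an achiral Lewis acid (Yb(OTf)3) to racemic malonate F5. Allylation as in step 5 gives racemic allylmalonate F6, and silanolate cleavage gives racemic dipotassium salt F7. Salt metathesis with 1-phenylethylammonium chloride gives two diastereomeric bis-ammonium salts, less soluble salt F8 and more soluble salt F9. These are separated by fractional crystallisation (classical resolution; the amine antipode is chosen so that the (R)-malonate crystallises). KOH sets the amine free from F8 and returns 10.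

**Step 3.**
- A second cyclopropanation of the remaining enol ether may occur.
- The very activated cyclopropane may ring-expand on the catalyst or on silica.

The fallback sets out from 5 and comes back at 7. 1,4-Addition of bromine to 5 gives 1,4-dibromo-2,3-dimethoxybut-2-ene F10. Sodium dimethyl malonate displaces one bromide to give bromo malonate F11. A second deprotonation of F11 closes the three-membered ring by intramolecular SN2′ displacement and gives 7. This is the classical route from 1,4-dihalobut-2-enes to 2-vinylcyclopropane-1,1-diesters.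

**Further compounds**
F1 | step 7 | potassium methyl 2-allyl-2-[(2R)-2-(2-allyl-4,5-dimethoxyphenoxy)-2,3-dimethoxybut-3-en-1-yl]propanedioate (half-ester salt, malonate carbon unassigned) | [K+].C=CCc1cc(OC)c(OC)cc1O[C@](C(=C)OC)(OC)CC(CC=C)(C(=O)OC)C([O-])=O
F2 | step 7 | methyl 2-allyl-2-(chlorocarbonyl)-(4R)-4-(2-allyl-4,5-dimethoxyphenoxy)-4,5-dimethoxyhex-5-enoate | C=CCc1cc(OC)c(OC)cc1O[C@](C(=C)OC)(OC)CC(CC=C)(C(=O)OC)C(=O)Cl
F3 | step 7 | methyl (5R)-1-allyl-5-(2-allyl-4,5-dimethoxyphenoxy)-4,5-dimethoxy-2-oxocyclohex-3-ene-1-carboxylate (C1 epimers) | C=CCc1cc(OC)c(OC)cc1O[C@]1(OC)CC(CC=C)(C(=O)OC)C(=O)C=C1OC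
F4 | step 7 | potassium (5R)-1-allyl-5-(2-allyl-4,5-dimethoxyphenoxy)-4,5-dimethoxy-2-oxocyclohex-3-ene-1-carboxylate | [K+].C=CCc1cc(OC)c(OC)cc1O[C@]1(OC)CC(CC=C)(C([O-])=O)C(=O)C=C1OC
F5 | step 4 | racemic dimethyl 2-[2-(2-allyl-4,5-dimethoxyphenoxy)-2,3-dimethoxybut-3-en-1-yl]propanedioate | C=CCc1cc(OC)c(OC)cc1OC(C(=C)OC)(OC)CC(C(=O)OC)C(=O)OC
F6 | step 4 | racemic dimethyl 2-allyl-2-[2-(2-allyl-4,5-dimethoxyphenoxy)-2,3-dimethoxybut-3-en-1-yl]propanedioate | C=CCc1cc(OC)c(OC)cc1OC(C(=C)OC)(OC)CC(CC=C)(C(=O)OC)C(=O)OC
F7 | step 4 | racemic dipotassium 2-allyl-2-[2-(2-allyl-4,5-dimethoxyphenoxy)-2,3-dimethoxybut-3-en-1-yl]propanedioate | [K+].[K+].C=CCc1cc(OC)c(OC)cc1OC(C(=C)OC)(OC)CC(CC=C)(C([O-])=O)C([O-])=O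
F8 | step 4 | bis(1-phenylethylammonium) salt of the (R)-allylmalonate (hand of the amine not drawn here or in F9) | CC([NH3+])c1ccccc1.CC([NH3+])c1ccccc1.C=CCc1cc(OC)c(OC)cc1O[C@](C(=C)OC)(OC)CC(CC=C)(C([O-])=O)C([O-])=O
F9 | step 4 | bis(1-phenylethylammonium) salt of the (S)-allylmalonate | CC([NH3+])c1ccccc1.CC([NH3+])c1ccccc1.C=CCc1cc(OC)c(OC)cc1O[C@@](C(=C)OC)(OC)CC(CC=C)(C([O-])=O)C([O-])=O
F10 | step 3 | 1,4-dibromo-2,3-dimethoxybut-2-ene | BrCC(OC)=C(OC)CBr
F11 | step 3 | dimethyl 2-(4-bromo-2,3-dimethoxybut-2-en-1-yl)propanedioate | COC(=O)C(CC(OC)=C(OC)CBr)C(=O)OC
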